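**Retrosynthetic overview**
1. Endgame: the 7α-OH comes from allylic oxidation of the 8(17)-ene. The C2 ketone is carried as a methyl enol ether. The C19 acetate comes from an axial ester. The C4 methyl goes in last, from the open α face.
2. Ring B is made by a one-carbon ring expansion of a trans-hydrindanone. Quaternary C10 shifts from C8 to a carbenoid carbon C9 that already carries the complete Z side chain.
3. Ring A is closed by metathesis between a vinyl group on C4 and a 2-methoxyallyl group on C10.
4. C5 and C10 are set by an enantioselective three-component coupling on 2-methylcyclopent-2-enone.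
5. Ring order: cyclopentanone (future ring B), then ring A, then expansion to ring B. The side chain comes from but-2-yn-1-ol and acrolein dimethyl acetal.

Assumption: positions carry the labdane numbers of the target (C1–C20; β = face of the C10 methyl, α = face of H-5), and the (S,S) ligand of step 7 is taken to give the drawn enantiomer, otherwise its mirror image is used.

**Step 1**
Reactants: 1 but-2-yn-1-ol
Product: 3 (Z)-3-iodobut-2-en-1-ol, via sodium oxaaluminacyclopentene 2 (not isolated)
Conditions: NaAlH2(OCH2CH2OMe)2, Et2O, 0 °C to rt; I2, THF, −78 °C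
Reagents that add atoms: iodine II
Why: Hydroxyl-directed trans-hydroalumination puts aluminium on C13 cis to the CH2O group, and iodinolysis with retention fixes the Z geometry of the side chain.

**Step 2**
Reactants: 3 (Z)-3-iodobut-2-en-1-ol
Product: 4 (Z)-tert-butyl[(3-iodobut-2-en-1-yl)oxy]diphenylsilane
Conditions: t-BuPh2SiCl, imidazole, CH2Cl2, rt
Reagents that add atoms: tert-butyl(chloro)diphenylsilane CC(C)(C)[Si](Cl)(c1ccccc1)c1ccccc1
Why: Standard silyl ether protection gives a group that survives acid, organolithium and hydride steps.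

**Step 3**
Reactants: 5 3,3-dimethoxyprop-1-ene; 4 (Z)-tert-butyl[(3-iodobut-2-en-1-yl)oxy]diphenylsilane
Product: 7 (Z)-tert-butyl[(6,6-dimethoxy-3-methylhex-2-en-1-yl)oxy]diphenylsilane, via B-alkyl borabicyclononane 6 (not isolated)
Conditions: 9-BBN-H, THF, rt; then 4, PdCl2(dppf) (3 mol %), aq NaOH, THF/DMF, 40 °C
Reagents that add atoms: none
Why: Anti-Markovnikov hydroboration followed by B-alkyl Suzuki–Miyaura coupling joins C12 to C13 with retention of the Z alkene.

**Step 4**
Reactants: 7 (Z)-tert-butyl[(6,6-dimethoxy-3-methylhex-2-en-1-yl)oxy]diphenylsilane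
Product: 8 (Z)-6-[(tert-butyldiphenylsilyl)oxy]-4-methylhex-4-enal
Conditions: pyridinium p-toluenesulfonate (cat.), acetone/H2O, 50 °C
Reagents that add atoms: water O
Why: Mild acetal hydrolysis frees the C9 aldehyde while the robust silyl ether and the alkene are untouched.

**Step 5**
Reactants: 8 (Z)-6-[(tert-butyldiphenylsilyl)oxy]-4-methylhex-4-enal
Product: 9 (Z)-tert-butyl[(6,6-dibromo-3-methylhex-2-en-1-yl)oxy]diphenylsilane
Conditions: P(OPh)3, Br2, CH2Cl2, −78 to 0 °C
Reagents that add atoms: bromine BrBr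
Why: Deoxygenative gem-dibromination with the preformed phosphite–bromine adduct leaves no free bromine to attack the alkene.

**Step 6**
Reactants: 10 2-methoxyprop-1-ene
Product: 11 3-bromo-2-methoxyprop-1-ene
Conditions: N-bromosuccinimide, pentane, 0 °C; distilled from K2CO3
Reagents that add atoms: N-bromosuccinimide O=C1CCC(=O)N1Br
Why: Electrophilic bromination of the enol ether followed by proton loss gives the allylic bromide, an acetonyl cation equivalent.

**Step 7**
Reactants: 12 methyl but-3-enoate; 13 2-methylcyclopent-2-en-1-one; 11 3-bromo-2-methoxyprop-1-ene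
Product: 16 methyl 2-[(1S,2S)-2-(2-methoxyprop-2-en-1-yl)-2-methyl-3-oxocyclopentyl]but-3-enoate (epimers at the ester α-carbon C4), via lithium dienolate 14 (not isolated), via lithium cyclopentenolate 15 (not isolated)
Conditions: LiN(iPr)2, (S,S)-1,2-dimethoxy-1,2-diphenylethane (1.2 equiv), toluene, −78 °C; 13, −78 °C; 11, DMPU, −78 to −40 °C
Reagents that add atoms: none
Why: Proposed new method: a C2-symmetric diether bound to lithium should make the known racemic α-selective Michael addition of lithium dienolates enantioselective on an α-methyl cyclopentenone, because ligated dienolate and enone carbonyl share one lithium in a closed eight-membered transition state that delivers the α-carbon (largest HOMO coefficient) to one face of C5, and the tetrasubstituted enolate 15 is then alkylated at low temperature faster than it exchanges protons and on the face opposite the new C5 substituent, which sets C10 (trans relation of C4 and C1, hence the later trans ring fusion); the closest known reaction type is the ligand-controlled asymmetric Michael addition of simple lithium ester enolates to enoates combined with three-component enone coupling.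

**Step 8**
Reactants: 16 methyl 2-[(1S,2S)-2-(2-methoxyprop-2-en-1-yl)-2-methyl-3-oxocyclopentyl]but-3-enoate
Product: 17 methyl (3aS,7aS)-6-methoxy-7a-methyl-1-oxo-2,3,3a,4,7,7a-hexahydro-1H-indene-4-carboxylate (trans-fused; C4 epimers)
Conditions: second-generation Grubbs catalyst (5 mol %), toluene, 80 °C, argon sparge
Reagents that add atoms: none
Why: Ring-closing metathesis starts at the monosubstituted vinyl group and closes onto the 1,1-disubstituted enol ether, giving ring A with C2 masked as a methyl enol ether.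

**Step 9**
Reactants: 17 trans-hydrindenone keto ester; 9 (Z)-tert-butyl[(6,6-dibromo-3-methylhex-2-en-1-yl)oxy]diphenylsilane
Product: 22 trans-decalone (8-oxo; 9β side chain/9α-H; 10β-methyl; 5α-H; C2 methyl enol ether; C4 ester epimers), via dibromoalkyllithium 18 (not isolated), via dibromo alkoxide 19 (not isolated), via oxido carbenoid 20 (not isolated), via lithium enolate 21 (not isolated)
Conditions: 9 (1.5 equiv), THF/Et2O, −100 °C, LiN(iPr)2 added dropwise; n-BuLi, −100 to −20 °C; H2O; K2CO3 (cat.), MeOH, rt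
Reagents that add atoms: none
Why: The β-oxido carbenoid ring enlargement is a semipinacol-type 1,2-shift in which the better migrating quaternary C10 moves from C8 to carbenoid carbon C9 with retention, turning the strained hydrindanone into the trans-decalone and forging the hindered C9–C10 bond, and C9 is then set by base equilibration to the equatorial β side chain.

**Step 10**
Reactants: 22 trans-decalone
Product: 23 8(17)-methylene decalin ester
Conditions: Ph3PCH3Br, KOtBu, toluene, 80 °C
Reagents that add atoms: methyltriphenylphosphonium bromide C[P+](c1ccccc1)(c1ccccc1)c1ccccc1.[Br-]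
Why: Wittig methylenation of the only ketone installs C17, and any base epimerisation at C9 returns to the favoured equatorial isomer.

**Step 11**
Reactants: 23 8(17)-methylene decalin ester
Product: 25 4α-methyl-4β-carbomethoxy decalin, via lithium ester dienolate 24 (not isolated)
Conditions: LiN(iPr)2, THF/DMPU, −78 °C; MeI, −78 to −20 °C
Reagents that add atoms: iodomethane CI
Why: α-Alkylation of the exocyclic ester dienolate occurs from the α face because the β face is blocked by the axial C10 methyl, so the methyl becomes equatorial and the ester (C19) axial, which sets C4.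

**Step 12**
Reactants: 25 4α-methyl-4β-carbomethoxy decalin
Product: 26 C19 primary alcohol
Conditions: LiAlH4, Et2O, 0 °C to rt; aq NaOH work-up
Reagents that add atoms: none
Why: Hydride reduction of the only carbonyl group gives the neopentyl alcohol, and the enol ether, alkenes and silyl ether are inert.

**Step 13**
Reactants: 26 C19 primary alcohol
Product: 27 C19 acetate
Conditions: Ac2O, pyridine, DMAP (cat.), CH2Cl2, rt
Reagents that add atoms: acetic anhydride CC(=O)OC(C)=O
Why: Nucleophile-catalysed acetylation of the single free hydroxyl places the acetate before any other alcohol is unveiled.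

**Step 14**
Reactants: 27 C19 acetate
Product: 28 2-oxo decalin acetate
Conditions: oxalic acid (cat.), wet SiO2, CH2Cl2, rt
Reagents that add atoms: water O
Why: Mild enol ether hydrolysis releases the ketone at C2 only, and no alkene lies in reach for conjugation.

**Step 15**
Reactants: 28 2-oxo decalin acetate
Product: 29 7α-hydroxy silyl ether
Conditions: SeO2 (0.3 equiv), t-BuOOH (2 equiv), CH2Cl2, 0 °C to rt
Reagents that add atoms: selenium dioxide O=[Se]=O; tert-butyl hydroperoxide CC(C)(C)OO
Why: In the selenium dioxide allylic oxidation (ene step, then 2,3-shift) selenium bonds to C17 from the open α face while the axial 7α-H is removed, and oxygen returns to C7 on that face, which gives the axial 7α-alcohol; CH2 reacts before CH, so C9 is spared.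

**Step 16**
Reactants: 29 7α-hydroxy silyl ether
Product: 30 target CNP0277693.2
Conditions: HF·pyridine, pyridine, THF, 0 °C to rt
Reagents that add atoms: none
Why: Buffered fluoride desilylation frees the C15 allylic alcohol without touching the acetate, the ketone or the allylic 7-alcohol.

**Compound list**
1 | but-2-yn-1-ol | CC#CCO | starting material
2 | sodium 2,2-bis(2-methoxyethoxy)-3-methyl-1,2-oxaaluminacyclopent-3-en-2-uide | [Na+].CC1=CCO[Al-]1(OCCOC)OCCOC | intermediate
3 | (Z)-3-iodobut-2-en-1-ol | C/C(I)=C/CO | intermediate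
4 | (Z)-tert-butyl[(3-iodobut-2-en-1-yl)oxy]diphenylsilane | C/C(I)=C/CO[Si](c1ccccc1)(c1ccccc1)C(C)(C)C | intermediate
5 | 3,3-dimethoxyprop-1-ene | C=CC(OC)OC | starting material
6 | 9-(3,3-dimethoxypropyl)-9-borabicyclo[3.3.1]nonane | COC(OC)CCB1C2CCCC1CCC2 | intermediate
7 | (Z)-tert-butyl[(6,6-dimethoxy-3-methylhex-2-en-1-yl)oxy]diphenylsilane | COC(OC)CC/C(C)=C\CO[Si](c1ccccc1)(c1ccccc1)C(C)(C)C | intermediate
8 | (Z)-6-[(tert-butyldiphenylsilyl)oxy]-4-methylhex-4-enal | O=CCC/C(C)=C\CO[Si](c1ccccc1)(c1ccccc1)C(C)(C)C | intermediate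
9 | (Z)-tert-butyl[(6,6-dibromo-3-methylhex-2-en-1-yl)oxy]diphenylsilane | BrC(Br)CC/C(C)=C\CO[Si](c1ccccc1)(c1ccccc1)C(C)(C)C | intermediate
10 | 2-methoxyprop-1-ene | C=C(C)OC | starting material
11 | 3-bromo-2-methoxyprop-1-ene | C=C(CBr)OC | intermediate
12 | methyl but-3-enoate | C=CCC(=O)OC | starting material
13 | 2-methylcyclopent-2-en-1-one | CC1=CCCC1=O | starting material
14 | lithium 1-methoxybuta-1,3-dien-1-olate | [Li+].[O-]C(OC)=CC=C | intermediate
15 | lithium 2-methyl-3-[1-(methoxycarbonyl)allyl]cyclopent-1-en-1-olate (C5 set) | [Li+].[O-]C1=C(C)[C@H](C(C=C)C(=O)OC)CC1 | intermediate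
16 | methyl 2-[(1S,2S)-2-(2-methoxyprop-2-en-1-yl)-2-methyl-3-oxocyclopentyl]but-3-enoate, C4 epimers | O=C1CC[C@@H](C(C=C)C(=O)OC)[C@]1(C)CC(=C)OC | intermediate
17 | methyl (3aS,7aS)-6-methoxy-7a-methyl-1-oxo-2,3,3a,4,7,7a-hexahydro-1H-indene-4-carboxylate, trans-fused, C4 epimers | O=C1CC[C@H]2C(C(=O)OC)C=C(OC)C[C@]12C | intermediate
18 | (Z)-1,1-dibromo-6-(tert-butyldiphenylsilyloxy)-4-methylhex-4-enyllithium | [Li]C(Br)(Br)CC/C(C)=C\CO[Si](c1ccccc1)(c1ccccc1)C(C)(C)C | intermediate
19 | lithium 8β-alkoxide of the adduct of 18 and 17 (dibromoalkyl group on the α face of C8) | [Li+].[O-][C@@]1(C(Br)(Br)CC/C(C)=C\CO[Si](c3ccccc3)(c3ccccc3)C(C)(C)C)CC[C@H]2C(C(=O)OC)C=C(OC)C[C@]12C | intermediate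
20 | β-oxido carbenoid (C9 bears Li and Br) | [Li+].[O-][C@@]1(C([Li])(Br)CC/C(C)=C\CO[Si](c3ccccc3)(c3ccccc3)C(C)(C)C)CC[C@H]2C(C(=O)OC)C=C(OC)C[C@]12C | intermediate
21 | lithium 8(9)-enolate of the ring-expanded decalone | [Li+].[O-]C1=C(CC/C(C)=C\CO[Si](c3ccccc3)(c3ccccc3)C(C)(C)C)[C@@]2(C)CC(OC)=CC(C(=O)OC)[C@@H]2CC1 | intermediate
22 | methyl 15-(tert-butyldiphenylsilyloxy)-2-methoxy-8-oxo-17,18-dinorlabda-2,13Z-dien-19-oate (trans-decalin, 9α-H, C4 epimers) | O=C1CC[C@H]2C(C(=O)OC)C=C(OC)C[C@]2(C)[C@H]1CC/C(C)=C\CO[Si](c1ccccc1)(c1ccccc1)C(C)(C)C | intermediate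
23 | methyl 15-(tert-butyldiphenylsilyloxy)-2-methoxy-18-norlabda-2,8(17),13Z-trien-19-oate (C4 epimers) | C=C1CC[C@H]2C(C(=O)OC)C=C(OC)C[C@]2(C)[C@H]1CC/C(C)=C\CO[Si](c1ccccc1)(c1ccccc1)C(C)(C)C | intermediate
24 | lithium ester dienolate of 23 (C4 planar) | [Li+].C=C1CC[C@H]2C(=C([O-])OC)C=C(OC)C[C@]2(C)[C@H]1CC/C(C)=C\CO[Si](c1ccccc1)(c1ccccc1)C(C)(C)C | intermediate
25 | methyl 15-(tert-butyldiphenylsilyloxy)-2-methoxylabda-2,8(17),13Z-trien-19-oate (4α-methyl, 4β-ester) | C=C1CC[C@H]2[C@@](C)(C(=O)OC)C=C(OC)C[C@]2(C)[C@H]1CC/C(C)=C\CO[Si](c1ccccc1)(c1ccccc1)C(C)(C)C | intermediate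
26 | 15-(tert-butyldiphenylsilyloxy)-2-methoxylabda-2,8(17),13Z-trien-19-ol | C=C1CC[C@H]2[C@@](C)(CO)C=C(OC)C[C@]2(C)[C@H]1CC/C(C)=C\CO[Si](c1ccccc1)(c1ccccc1)C(C)(C)C | intermediate
27 | 15-(tert-butyldiphenylsilyloxy)-2-methoxylabda-2,8(17),13Z-trien-19-yl acetate | C=C1CC[C@H]2[C@@](C)(COC(C)=O)C=C(OC)C[C@]2(C)[C@H]1CC/C(C)=C\CO[Si](c1ccccc1)(c1ccccc1)C(C)(C)C | intermediate
28 | 15-(tert-butyldiphenylsilyloxy)-2-oxolabda-8(17),13Z-dien-19-yl acetate | C=C1CC[C@H]2[C@@](C)(COC(C)=O)CC(=O)C[C@]2(C)[C@H]1CC/C(C)=C\CO[Si](c1ccccc1)(c1ccccc1)C(C)(C)C | intermediate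
29 | 15-(tert-butyldiphenylsilyloxy)-7α-hydroxy-2-oxolabda-8(17),13Z-dien-19-yl acetate | C=C1[C@H](O)C[C@H]2[C@@](C)(COC(C)=O)CC(=O)C[C@]2(C)[C@H]1CC/C(C)=C\CO[Si](c1ccccc1)(c1ccccc1)C(C)(C)C | intermediate
30 | 7α,15-dihydroxy-2-oxolabda-8(17),13Z-dien-19-yl acetate (CNP0277693.2) | C=C1[C@H](O)C[C@H]2[C@@](C)(COC(C)=O)CC(=O)C[C@]2(C)[C@H]1CC/C(C)=C\CO | target

**Step count:** 16 steps in total. The longest linear sequence is 13 steps (steps 1–5, then 9–16).

**The three steps most likely to fail**

**Step 7 (the proposed new step).**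
- Risks: low enantioselectivity, 1,2- or γ-attack of the dienolate, and proton transfer from C4–H to enolate 15 before the alkylation.
- Start and return: the fallback sets out from 11, 12 and 13 and comes back at 17. It swaps asymmetric induction for a classical resolution.
- Racemic series: the coupling is run without ligand in THF/DMPU, using the known α-selective Michael addition of lithium dienolates with enolate trapping. This gives the racemic keto ester F1, and metathesis as in step 8 gives the racemic hydrindenone F2.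
- Resolution: NaBH4 attacks the ketone from the α face and gives the racemic 8β-alcohol F3. Esterification with (S)-2-methoxy-2-phenylacetic acid (DCC, DMAP) gives two diastereomeric esters, which are separated by chromatography and crystallisation.
- Return to the route: the wanted mandelate ester F4 is cleaved with K2CO3 in MeOH to the enantiopure alcohol F5. Buffered Dess–Martin oxidation of F5 gives 17.

**Step 9.**
- Risks: enolisation of 17 in place of addition, decay of the carbenoid by hydride shift, and competing migration of C7.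
- Start and return: the fallback sets out from 8 and 17 and comes back at 22. It replaces the basic carbenoid by a cationic semipinacol shift.
- Addition: aldehyde 8 is turned with MeSeH and ZnCl2 into the bis(methylseleno)acetal F6. n-BuLi cleaves one C–Se bond to the non-basic α-selenoalkyllithium F7, which adds cleanly to hindered enolisable ketones and gives the β-hydroxy selenide F8.
- Rearrangement: AgBF4 on basic alumina in CH2Cl2 ionises the C9–Se bond. The more substituted C10 migrates, and the same K2CO3/MeOH equilibration gives 22.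

**Step 15.**
- Risks: oxidation at the side-chain alkene (C12 or C16) and overoxidation to the 7-ketone.
- Start and return: the fallback sets out from 28 and comes back at 30. It deactivates the side-chain alkene electronically.
- Sequence: HF·pyridine gives the 15-alcohol F9, and Ac2O in pyridine gives the 15,19-diacetate F10, whose allylic acetate slows the 13-ene as in geranyl acetate. The same SeO2/t-BuOOH oxidation gives the 7α-hydroxy diacetate F11.
- Final release: K2CO3 in MeOH at 0 °C removes the unhindered allylic 15-acetate much faster than the axial neopentyl 19-acetate and gives 30.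

**Further compounds**
F1 | step 7 | racemic methyl 2-[trans-2-(2-methoxyprop-2-en-1-yl)-2-methyl-3-oxocyclopentyl]but-3-enoate | O=C1CC[C@@H](C(C=C)C(=O)OC)[C@]1(C)CC(=C)OC.O=C1CC[C@H](C(C=C)C(=O)OC)[C@@]1(C)CC(=C)OC
F2 | step 7 | racemic trans-fused methyl 6-methoxy-7a-methyl-1-oxo-2,3,3a,4,7,7a-hexahydro-1H-indene-4-carboxylate | O=C1CC[C@H]2C(C(=O)OC)C=C(OC)C[C@]12C.O=C1CC[C@@H]2C(C(=O)OC)C=C(OC)C[C@@]12C
F3 | step 7 | racemic 1β-hydroxy analogue of F2 | O[C@H]1CC[C@H]2C(C(=O)OC)C=C(OC)C[C@]12C.O[C@@H]1CC[C@@H]2C(C(=O)OC)C=C(OC)C[C@@]12C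
F4 | step 7 | (S)-2-methoxy-2-phenylacetate of the wanted alcohol enantiomer | CO[C@H](C(=O)O[C@H]1CC[C@H]2C(C(=O)OC)C=C(OC)C[C@]12C)c1ccccc1
F5 | step 7 | enantiopure methyl (3aS,7aS)-1β-hydroxy-6-methoxy-7a-methyl-2,3,3a,4,7,7a-hexahydro-1H-indene-4-carboxylate | O[C@H]1CC[C@H]2C(C(=O)OC)C=C(OC)C[C@]12C
F6 | step 9 | (Z)-tert-butyl{[3-methyl-6,6-bis(methylselanyl)hex-2-en-1-yl]oxy}diphenylsilane | C[Se]C([Se]C)CC/C(C)=C\CO[Si](c1ccccc1)(c1ccccc1)C(C)(C)C
F7 | step 9 | (Z)-6-(tert-butyldiphenylsilyloxy)-4-methyl-1-(methylselanyl)hex-4-enyllithium | [Li]C([Se]C)CC/C(C)=C\CO[Si](c1ccccc1)(c1ccccc1)C(C)(C)C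
F8 | step 9 | β-hydroxy selenide from F7 and 17 (8β-OH) | O[C@@]1(C([Se]C)CC/C(C)=C\CO[Si](c3ccccc3)(c3ccccc3)C(C)(C)C)CC[C@H]2C(C(=O)OC)C=C(OC)C[C@]12C
F9 | step 15 | 15-hydroxy-2-oxolabda-8(17),13Z-dien-19-yl acetate | C=C1CC[C@H]2[C@@](C)(COC(C)=O)CC(=O)C[C@]2(C)[C@H]1CC/C(C)=C\CO
F10 | step 15 | 2-oxolabda-8(17),13Z-diene-15,19-diyl diacetate | C=C1CC[C@H]2[C@@](C)(COC(C)=O)CC(=O)C[C@]2(C)[C@H]1CC/C(C)=C\COC(C)=O
F11 | step 15 | 7α-hydroxy-2-oxolabda-8(17),13Z-diene-15,19-diyl diacetate | C=C1[C@H](O)C[C@H]2[C@@](C)(COC(C)=O)CC(=O)C[C@]2(C)[C@H]1CC/C(C)=C\COC(C)=O
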